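The constants were chosen freely; the result is computed.

The ratio of charged Z to a crossover charge, reckoned below, tells which order in Z the yield of DZD shows across these flasks.

    X ⇌ D, rate k1*(csat - [D]) (k1 = 0.43 s⁻¹, csat = 5.7 mM)
    D + ZD → DZD (k2 = 0.41 M⁻¹ s⁻¹)
    D → G (k3 = 0.17 s⁻¹)
    Z + ZD → ZZD (k4 = 0.024 M⁻¹ s⁻¹)
    D + DDZD → DDDZD (k5 = 0.13 M⁻¹ s⁻¹)
    D + DZD → DDZD (k6 = 0.55 M⁻¹ s⁻¹)
    Z + D → ZD (k7 = 1.1 M⁻¹ s⁻¹)

| setting | noon | dawn | autumn | spring | summer |
|---|---|---|---|---|---|
| Z | 0.012 M | 0.030 M | 0.10 M | 0.30 M | 1.0 M |
| X | 5.7 mM (held) | 5.7 mM (held) | 5.7 mM (held) | 5.7 mM (held) | 5.7 mM (held) |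
| time | 1.0 min | 1.0 min | 1.0 min | 1.0 min | 1.0 min |

- in percentages every species weighs as the Z in it: one ZZD counts as two
- at the start none of D is dissolved
- "hardly changes" means that all values lie within two and a half points (for a concentration: within two and a half percent of the largest)
- run time (noon): 1.0 min

1. [DZD] at the end for noon, dawn, autumn, spring, summer, in this order
2. the course of these numbers from the first flask to the last (falls all the way / hardly changes / rises, then falls / falls, then rises / rises all the way)

From an empty start, cD approaches its level with a time constant of about 1.67 s, far shorter than the run. X feeds D, while the return to X, the step to G and the step Z + D remove it, so this steady-state level falls as cZ rises. Their balance gives the crossover charge cZ*, the sum of the transfer coefficient and the constant of the step to G, divided by the constant of Z + D: 0.545 M. At that charge, Z removes D as fast as the other two routes together. Without Z, cD stands at 4.08 mM, and with Z it stands at this level divided by one plus cZ/cZ*.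

ZD then grows in proportion to cD, cZ and time, and DZD forms from ZD and D. My own reckoning therefore takes cDZD as half the product of the constants of Z + D and D + ZD, times cD squared, cZ and time squared.

| Flask | cZ/cZ* | cD | cDZD reckoned |
|---|---|---|---|
| noon | 0.0220 | 4.00 mM | 1.56 × 10⁻⁴ M |
| dawn | 0.0550 | 3.87 mM | 3.65 × 10⁻⁴ M |
| autumn | 0.183 | 3.45 mM | 9.67 × 10⁻⁴ M |
| spring | 0.550 | 2.64 mM | 0.00169 M |
| summer | 1.83 | 1.44 mM | 0.00169 M |

Down the table, the local order in Z is one minus the ratio, divided by one plus the ratio. It is 0.957 at noon and −0.294 in summer. The spring and summer rows nearly tie, since the product of their charges matches cZ* squared, so the reckoned peak lies between them, at cZ*. The rule keeps Z at its charge, yet at noon the step Z + D, first order in Z at this cD, uses about 23.2% of it by the end, so the reckoned numbers stand high.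

The forecast gives 1.250 × 10⁻⁴ M, 3.000 × 10⁻⁴ M, 8.000 × 10⁻⁴ M, 0.00135 M and 0.0011 M, with the course rises, then falls, on the ground that “the lower D and the diversion of ZD into ZZD outweigh the extra Z”. Its course matches mine, but its summer value stands lower than my 0.00169 M.

The flasks give 1.25 × 10⁻⁴ M, 2.95 × 10⁻⁴ M, 7.84 × 10⁻⁴ M, 0.00134 M and 0.00110 M, so the course is rises, then falls. The row turns at a reading of 0.44 M, below cZ*. In summer, the unbound Z left at the end is 87% of the charge, or 1.59 times cZ*, which gives cD = 1.58 mM against 1.55 mM in the flask. In spring, with 82% left, the same division gives 2.82 mM against 2.77 mM in the flask after 1.00 min.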